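Late in a run, once every portion is in, free monomer falls without refill, so the last readings carry the rate of that run.

| setting | alpha | gamma | flask |
|---|---|---|---|
| free monomer | 0.95 M (in portions, 4) | 0.95 M (in portions, 4) | 0.95 M (in portions, 4) |
| initiator | 13 mM | 21 mM | 9.5 mM |
| radical scavenger | 0.66 mM | 0.66 mM | 0.66 mM |
| remark | run made earlier; portions every 30 min | run made earlier; portions every 30 min | the portions of free monomer follow each other after 30 min, the first at the start |
| time |  |  | 5.0 h |

| run | time / h | free monomer / % | monomer in chains / % | isomer of the product / % |
|---|---|---|---|---|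
| alpha | 0.200 | 24.6 | 0.6 | 0.4 |
| alpha | 0.667 | 47.8 | 2.4 | 0 |
| alpha | 1.00 | 44.4 | 5.9 | 0 |
| alpha | 1.50 | 60.9 | 12.8 | 1.7 |
| alpha | 2.50 | 69.0 | 28.2 | 3.2 |
| alpha | 3.00 | 61.4 | 33.6 | 4.0 |
| alpha | 4.00 | 49.0 | 43.4 | 6.8 |
| gamma | 0.500 | 23.1 | 2.0 | 1.0 |
| gamma | 1.00 | 41.6 | 7.7 | 0.3 |
| gamma | 1.50 | 56.7 | 16.0 | 1.5 |
| gamma | 2.50 | 61.1 | 34.6 | 3.0 |
| gamma | 3.00 | 53.0 | 40.9 | 5.9 |
| gamma | 4.00 | 39.8 | 50.6 | 8.0 |

(scatter of a reading: 0.5 percentage points)

1. the state of affairs at 5.0 h: stopped, and by what, or still going (all of the free monomer has reacted / forward and back rates have come level / it is still moving)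
2. conversion of free monomer at 5.0 h
3. amount of monomer in chains at 5.0 h, in percent of the free monomer charged
4. amount of isomer of the product at 5.0 h, in percent of the free monomer charged

- steps thought possible: initiator -> 2 initiating radical; free monomer + initiating radical -> growing radical + monomer in chains; monomer in chains <-> isomer of the product; free monomer + growing radical -> monomer in chains + growing radical; free monomer -> decomposition product; 2 growing radical -> dead chain; growing radical + radical scavenger -> ended chains
- the reaction counts as stopped when no species that holds the free monomer changes by six tenths of a point or more over the second half of the time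

Between the last two readings of each run, the logarithm of free monomer falls at 0.226 h⁻¹ in the alpha run and at 0.286 h⁻¹ in the gamma run. Their ratio, 1.27, reads like the root of the initiator ratio, 1.27. Scaling the alpha value by that root gives, for the flask:

late constant = alpha value × √(flask initiator / alpha initiator) = 0.193 h⁻¹

Call this pseudo-first-order constant the late decay constant.

Turned round: to have stopped with its free monomer used up, the flask would need a half-life short against the 3.50 h after the last portion. The reckoned half-life, 3.59 h, is about as long as that. Reckoned with this constant, free monomer in the flask loses 38.3% of what stands over the second half of the time, so the flask is reckoned as still moving.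

First round, as if the whole charge stood at the last portion:

free monomer at the end = exp(−late constant × time after the last portion) = 50.9%

Second round, putting back the earlier loss, estimated from the alpha readings of monomer in chains plus isomer of the product at 1.50 h, scaled by the same root:

loss = 12.4%, free monomer = 44.6%, conversion = 55.4%

The forecast, holding that “so the rate goes as √[I]”, said it is still moving, with conversion 52.5% (48% to 57%), monomer in chains 44.2% and isomer of the product 8.3%, a conversion lower than this reckoning.

The flask gives: it is still moving, conversion 53.7%, monomer in chains 45.3%, isomer of the product 8.09%.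

    initiator → 2 initiating radical (k = 0.0600 h⁻¹)
    free monomer + initiating radical → growing radical + monomer in chains (k = 68000 M⁻¹ s⁻¹)
    monomer in chains ⇌ isomer of the product (K = 0.270, k = 0.140 h⁻¹)
    free monomer + growing radical → monomer in chains + growing radical, rate k4*[growing radical]*[free monomer] (k = 2.40 × 10⁶ M⁻¹ h⁻¹)
    free monomer → decomposition product (k = 0.00120 h⁻¹)
    2 growing radical → dead chain (k = 2.20 × 10⁷ M⁻¹ s⁻¹)
    growing radical + radical scavenger → ended chains (k = 4.00 × 10⁷ M⁻¹ s⁻¹)

At 5.0 h the flask is not at rest: 46% of the charged free monomer remains, and the half-life of free monomer by its growth step into chains stands at 4.0 h, close to the reckoned 3.59 h. Left until 50.0 h, the flask reaches a conversion of 99.6%, with monomer in chains at 77.9% and isomer of the product at 21.0%.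

In a second flask, charged alike but with 0.038 M of initiator, the late decay constant becomes 0.386 h⁻¹, and the same two rounds give 19.5% free monomer at 5.0 h. That flask holds 20.1%.

The data come from a simulation on assumed constants.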